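**Plan**

1. The retrosynthesis cuts ring C at O1–C2 and C4–C4a, which gives 2,3,4,5-tetramethoxyphenol and methyl 2-methoxy-3-oxo-3-phenylpropanoate.
2. The enabling feature is that ring A carries methoxyls on C5, C6, C7 and C8. The phenol therefore has a single free ortho carbon (the future C4a), activated by an ortho and a para methoxyl, and C2–C3–C4 with its 3-OMe and 2-phenyl is a complete three-carbon keto ester.
3. The phenol C–O bond is traced through an aryl aldehyde to 1,2,3,4-tetramethoxybenzene. The keto ester is cut between its α-carbon and the benzoyl carbon (flavone C3–C2) into methyl methoxyacetate and benzoyl chloride.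
4. Forward, rings A and B are bought and the two fragments are made separately (two steps and one step). Ring C, the only ring formed, closes last in a one-pot thermal annulation.
5. There is no stereochemistry to set: the target is planar and achiral, and the racemic α-carbon of the keto ester ends as the sp2 carbon C3.

Key step: step 4

Remark: the target has no stereogenic element, so the compound itself is the single stereoisomer asked for; 1,2,3,4-tetramethoxybenzene, methyl methoxyacetate and benzoyl chloride are assumed to be catalogue chemicals.

**Route**

Step 1
Reactants: 1 1,2,3,4-tetramethoxybenzene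
Product: 3 2,3,4,5-tetramethoxybenzaldehyde, via aryl(chloro)methyl methyl ether 2 (not isolated)
Conditions: Cl2CHOMe (1.2 equiv), TiCl4 (2 equiv), CH2Cl2, 0 °C; then ice–water
Reagents that add atoms: dichloromethyl methyl ether, COC(Cl)Cl; water, O
Why: Rieche formylation (Friedel–Crafts alkylation by the TiCl4-activated dichloromethyl ether, then hydrolysis of α-chloro ether 2) should work because the two free positions of 1 are equivalent by symmetry, each is ortho to one methoxyl and para to another, and the aldehyde deactivates the ring against a second substitution.

Step 2
Reactants: 3 2,3,4,5-tetramethoxybenzaldehyde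
Product: 5 2,3,4,5-tetramethoxyphenol, via 2,3,4,5-tetramethoxyphenyl formate 4 (not isolated)
Conditions: 30% aq. H2O2 (1.3 equiv), cat. H2SO4, MeOH, rt
Reagents that add atoms: hydrogen peroxide, OO
Why: In this acid-catalysed Dakin oxidation (Baeyer–Villiger type) the aryl group of the peroxy hemiacetal, made electron-rich by its ortho and para methoxyls, should migrate in preference to hydride to give formate 4, which methanol cleaves in the same pot.

Step 3
Reactants: 6 methyl methoxyacetate; 7 benzoyl chloride
Product: 10 methyl 2-methoxy-3-oxo-3-phenylpropanoate, via lithium enolate of methyl methoxyacetate 8 (not isolated), via lithium enolate of the keto ester 9 (not isolated)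
Conditions: 6 (2.2 equiv), LDA (2.1 equiv), THF, −78 °C; then 7 (1.0 equiv), −78 °C; 1 M HCl
Reagents that add atoms: none
Why: This is a crossed Claisen-type C-acylation in which the chelated lithium enolate 8 attacks the acid chloride at carbon and a second equivalent of 8 converts the more acidic product into its enolate 9, which shields it from a second acylation until the acidic quench returns 10 and the sacrificial equivalent of 6.

Step 4
Reactants: 5 2,3,4,5-tetramethoxyphenol; 10 methyl 2-methoxy-3-oxo-3-phenylpropanoate
Product: 14 3,5,6,7,8-pentamethoxyflavone, via benzoyl(methoxy)ketene 11 (not isolated), via aryl keto ester 12 (not isolated), via o-hydroxyaryl 1,3-diketone 13 (not isolated)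
Conditions: 5 (1 equiv), 10 (2.5 equiv, in portions), Ph2O, 250 °C, Ar sweep (−MeOH, −H2O)
Reagents that add atoms: none
Why: At 250 °C the enol form of 10 should expel methanol to give acylketene 11, which the phenol traps reversibly at oxygen (ester 12, a reservoir that reverts to 11 and 5) and irreversibly at its one unsubstituted ring carbon C6 (ortho to OH, ortho to the 5-OMe, para to the 3-OMe), forming the C4–C4a bond of diketone 13. The phenolic oxygen of 13 then adds to the benzoyl carbonyl in a 6-exo-trig closure and the hemiketal loses water, forming O1–C2 and the aromatic 4-pyranone ring C. The closest known reaction type is the Mentzer pyrone synthesis, the uncatalysed thermal variant of the Simonis chromone condensation of phenols with β-keto esters, which also accepts α-substituted benzoylacetates. No stereocentre is formed, and the racemic α-carbon of 10 ends as the sp2 carbon C3. Regiochemistry cannot stray because C6 is the only free ring position, and chromone is favoured over coumarin because, without acid, the ketene carbon (future C4) is the only electrophile strong enough to reach the ring, while the α-methoxyl hinders Pechmann-type attack of the ketone carbon. Continuous removal of methanol and water in the argon stream should drive both equilibria and protect 11 from hydrolysis and decarboxylation, which is also why 10 is used in excess.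

**Compound list**

1 | 1,2,3,4-tetramethoxybenzene | COc1ccc(OC)c(OC)c1OC | starting material
2 | 1-[chloro(methoxy)methyl]-2,3,4,5-tetramethoxybenzene (racemic, formed in situ) | COC(Cl)c1cc(OC)c(OC)c(OC)c1OC | intermediate
3 | 2,3,4,5-tetramethoxybenzaldehyde | COc1cc(C=O)c(OC)c(OC)c1OC | intermediate
4 | 2,3,4,5-tetramethoxyphenyl formate (formed in situ) | COc1cc(OC=O)c(OC)c(OC)c1OC | intermediate
5 | 2,3,4,5-tetramethoxyphenol | COc1cc(O)c(OC)c(OC)c1OC | intermediate
6 | methyl methoxyacetate | COCC(=O)OC | starting material
7 | benzoyl chloride | O=C(Cl)c1ccccc1 | starting material
8 | lithium enolate of 6 (chelated, α-methoxyl cis to the enolate oxygen, formed in situ) | [Li+].C(/OC)=C(/[O-])OC | intermediate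
9 | lithium enolate of 10 (chelated, enolate oxygen cis to the ester carbonyl, formed in situ) | [Li+].C(/C(=O)OC)(OC)=C(/[O-])c1ccccc1 | intermediate
10 | methyl 2-methoxy-3-oxo-3-phenylpropanoate (racemic, enolisable) | COC(=O)C(OC)C(=O)c1ccccc1 | intermediate
11 | benzoyl(methoxy)ketene, 2-methoxy-3-phenylprop-1-ene-1,3-dione (formed in situ) | COC(=C=O)C(=O)c1ccccc1 | intermediate
12 | 2,3,4,5-tetramethoxyphenyl 2-methoxy-3-oxo-3-phenylpropanoate (racemic, formed in situ) | COc1cc(OC(=O)C(OC)C(=O)c2ccccc2)c(OC)c(OC)c1OC | intermediate
13 | 1-(2-hydroxy-3,4,5,6-tetramethoxyphenyl)-2-methoxy-3-phenylpropane-1,3-dione (racemic, formed in situ) | COc1c(O)c(C(=O)C(OC)C(=O)c2ccccc2)c(OC)c(OC)c1OC | intermediate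
14 | 3,5,6,7,8-pentamethoxyflavone, 3,5,6,7,8-pentamethoxy-2-phenyl-4H-chromen-4-one (achiral) | COc1c(OC)c(OC)c2c(=O)c(OC)c(-c3ccccc3)oc2c1OC | target

**Count**

Total steps: 4. Longest linear sequence: 3 steps (steps 1, 2 and 4); step 3 is a one-step branch that joins at step 4.

**Steps most likely to fail**

Step 4. C-acylation of the ring by the ketene may be too slow compared with ketene dimerisation or with hydrolysis and decarboxylation by the water released, and closure through the ketone carbon would lead to a coumarin. The fallback sets out from phenol 5 and comes back to the route at diketone 13, building the two bonds one at a time. Friedel–Crafts ortho-acylation of 5 with methoxyacetic acid in BF3·OEt2 at 80 °C should give 1-(2-hydroxy-3,4,5,6-tetramethoxyphenyl)-2-methoxyethan-1-one F1. Benzoylation of its phenol with benzoyl chloride 7 in pyridine should give 2-(methoxyacetyl)-3,4,5,6-tetramethoxyphenyl benzoate F2. Baker–Venkataraman rearrangement (KOH, pyridine, 50 °C) then transfers the benzoyl group to the α-carbon and delivers 13, now isolated, which is cyclodehydrated to 14 with catalytic H2SO4 in acetic acid.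

Step 3. The enolate may be acylated at oxygen, the product enolate may be acylated a second time, or the ester enolate may condense with itself. The fallback sets out from methyl methoxyacetate 6 and comes back at keto ester 10, replacing the acylation by an aldol addition and an oxidation. Enolate 8 (LDA, THF, −78 °C) is added to benzaldehyde to give methyl 3-hydroxy-2-methoxy-3-phenylpropanoate F3 as a racemic mixture of diastereomers, which is of no consequence. Dess–Martin oxidation of the secondary alcohol in CH2Cl2 then gives 10; the aldolate cannot react twice, so over-acylation is excluded.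

Step 2. Hydride may migrate in place of the aryl group, giving the benzoic acid, or the electron-rich phenol may be oxidised further towards a quinone. The fallback sets out from 1,2,3,4-tetramethoxybenzene 1 and comes back at phenol 5, bypassing the aldehyde. Directed ortho-lithiation (n-BuLi, TMEDA, THF, 0 °C) should give (2,3,4,5-tetramethoxyphenyl)lithium F4. Quenching with trimethyl borate and aqueous HCl gives (2,3,4,5-tetramethoxyphenyl)boronic acid F5. Ipso-hydroxylation with H2O2 and NaOH at 0 °C then gives 5 under conditions where the oxidant meets the phenol only as its borate ester.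

**Further compounds**

F1 | step 4 | 1-(2-hydroxy-3,4,5,6-tetramethoxyphenyl)-2-methoxyethan-1-one | COCC(=O)c1c(O)c(OC)c(OC)c(OC)c1OC
F2 | step 4 | 2-(methoxyacetyl)-3,4,5,6-tetramethoxyphenyl benzoate | COCC(=O)c1c(OC(=O)c2ccccc2)c(OC)c(OC)c(OC)c1OC
F3 | step 3 | methyl 3-hydroxy-2-methoxy-3-phenylpropanoate (racemic mixture of diastereomers) | COC(=O)C(OC)C(O)c1ccccc1
F4 | step 2 | (2,3,4,5-tetramethoxyphenyl)lithium | [Li]c1cc(OC)c(OC)c(OC)c1OC
F5 | step 2 | (2,3,4,5-tetramethoxyphenyl)boronic acid | OB(O)c1cc(OC)c(OC)c(OC)c1OC
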